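**Retrosynthetic overview**

- Feature: the E-alkene C9=C10 lies between two oxygenated carbons, C8 (OMe) and C11 (OAc). Each is syn to its oxygenated neighbour (C7–OH, C12–OAc), so C9/C10 can be an acetylene unit joining two α-alkoxy aldehydes.
- Key disconnections: C8–C9 and C10–C11, made by two chelation-controlled alkynyl-Grignard additions in one flask, with O-methylation of the first alkoxide in between. The C9≡C10 alkyne is then reduced to the E-alkene by trans-hydrosilylation and protodesilylation.
- Ring order: the only ring, the 5,6-dihydro-2H-pyran-2-one (O1–C6), is closed last by O6-acryloylation and ring-closing metathesis at C3=C4. The C7 PMB ether is removed afterwards.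
- Fragments: the C4–C8 aldehyde (O7 PMB, O6 TBS; C6 and C7 from 2-deoxy-D-ribose), the C11–C13 aldehyde (O12 MOM; C12 from methyl (R)-lactate), and ethynylmagnesium bromide.

Key step: step 10

Remark: locants are those of the target (O1, C2 lactone carbonyl, C3=C4, C5, ring C6, side chain C7–C13); the allyl group of the intermediates is C5–C4 plus one CH2 that leaves as ethylene. C6, C7, C8, C11 and C12 keep the spatial arrangement of the target in every intermediate (encoded in the SMILES), while their CIP letters change with the protecting groups.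

**Route**

Step 1
Reactants: 1 2-deoxy-D-ribose
Product: 2 (2R,3S)-hex-5-ene-1,2,3-triol
Conditions: Ph3PCH3Br, KOt-Bu, THF, 0 °C to reflux
Reagents that add atoms: methyltriphenylphosphonium bromide, C[P+](c1ccccc1)(c1ccccc1)c1ccccc1.[Br-]
Why: Wittig methylenation of the open-chain aldehyde tautomer of the lactol with excess ylide should give the terminal alkene without touching the two carbinol centres that become C7 and C6.

Step 2
Reactants: 2 (2R,3S)-hex-5-ene-1,2,3-triol
Product: 3 (S)-1-[(R)-2,2-dimethyl-1,3-dioxolan-4-yl]but-3-en-1-ol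
Conditions: Me2C(OMe)2, p-TsOH·H2O (cat.), acetone, 0 °C to rt
Reagents that add atoms: 2,2-dimethoxypropane, COC(C)(C)OC
Why: Acid-catalysed transketalisation should favour the terminal O7/O8 dioxolane over the cis-4,5-disubstituted O6/O7 dioxolane and over the 1,3-dioxane with an axial methyl, leaving only the C6 hydroxyl free.

Step 3
Reactants: 3 (S)-1-[(R)-2,2-dimethyl-1,3-dioxolan-4-yl]but-3-en-1-ol
Product: 4 tert-butyl{[(S)-1-((R)-2,2-dimethyl-1,3-dioxolan-4-yl)but-3-en-1-yl]oxy}dimethylsilane
Conditions: TBSCl, imidazole, DMAP (cat.), DMF, rt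
Reagents that add atoms: tert-butyldimethylsilyl chloride, CC(C)(C)[Si](C)(C)Cl
Why: Imidazole-promoted silylation of the single free secondary alcohol installs the bulky, non-chelating ether needed at O6.

Step 4
Reactants: 4 tert-butyl{[(S)-1-((R)-2,2-dimethyl-1,3-dioxolan-4-yl)but-3-en-1-yl]oxy}dimethylsilane
Product: 5 (2R,3S)-3-(tert-butyldimethylsilyloxy)hex-5-ene-1,2-diol
Conditions: AcOH/H2O (4:1), rt
Reagents that add atoms: none
Why: Mild aqueous acid hydrolysis of the terminal acetonide should proceed while the secondary TBS ether, which is far slower to cleave and does not migrate under acidic conditions, stays in place.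

Step 5
Reactants: 5 (2R,3S)-3-(tert-butyldimethylsilyloxy)hex-5-ene-1,2-diol
Product: 6 (4R)-4-[(1S)-1-(tert-butyldimethylsilyloxy)but-3-en-1-yl]-2-(4-methoxyphenyl)-1,3-dioxolane (both epimers at the acetal carbon)
Conditions: 4-MeOC6H4CH(OMe)2, PPTS (cat.), CH2Cl2, rt
Reagents that add atoms: 4-methoxybenzaldehyde dimethyl acetal, COc1ccc(cc1)C(OC)OC
Why: Acid-catalysed transacetalisation of the only 1,2-diol gives the p-methoxybenzylidene acetal without regiochemical ambiguity; the acetal epimers converge in the next step.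

Step 6
Reactants: 6 (4R)-4-[(1S)-1-(tert-butyldimethylsilyloxy)but-3-en-1-yl]-2-(4-methoxyphenyl)-1,3-dioxolane
Product: 7 (2R,3S)-3-(tert-butyldimethylsilyloxy)-2-(4-methoxybenzyloxy)hex-5-en-1-ol
Conditions: i-Bu2AlH, CH2Cl2, −78 to 0 °C; aq KNa tartrate
Reagents that add atoms: none
Why: In this reductive acetal opening the aluminium binds the less hindered primary oxygen, that C–O bond breaks and hydride quenches the oxocarbenium ion, so the PMB group should end on the secondary O7 and the primary hydroxyl is freed.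

Step 7
Reactants: 7 (2R,3S)-3-(tert-butyldimethylsilyloxy)-2-(4-methoxybenzyloxy)hex-5-en-1-ol
Product: 8 (2S,3S)-3-(tert-butyldimethylsilyloxy)-2-(4-methoxybenzyloxy)hex-5-enal
Conditions: Dess–Martin periodinane, NaHCO3, CH2Cl2, 0 °C to rt
Reagents that add atoms: none
Why: Dess–Martin oxidation is non-basic, so the α-alkoxy aldehyde should form without epimerisation at C7 or β-elimination of the silyloxy group; it is used directly.

Step 8
Reactants: 9 methyl (R)-lactate
Product: 10 methyl (R)-2-(methoxymethoxy)propanoate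
Conditions: MOMCl, i-Pr2NEt, CH2Cl2, 0 °C to rt
Reagents that add atoms: chloromethyl methyl ether, COCCl
Why: O-alkylation of the secondary alcohol with the reactive α-chloro ether under amine base installs the chelating acetal ether without racemising the lactate centre.

Step 9
Reactants: 10 methyl (R)-2-(methoxymethoxy)propanoate
Product: 11 (R)-2-(methoxymethoxy)propanal
Conditions: i-Bu2AlH, Et2O, −78 °C; aq KNa tartrate
Reagents that add atoms: none
Why: Partial ester reduction stops at the aldehyde because the chelated aluminium hemiacetal is stable at −78 °C until work-up; the volatile aldehyde is used as a dried solution.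

Step 10
Reactants: 8 (2S,3S)-3-(tert-butyldimethylsilyloxy)-2-(4-methoxybenzyloxy)hex-5-enal; 12 ethynylmagnesium bromide; 11 (R)-2-(methoxymethoxy)propanal
Product: 16 (2R,3R,6S,7R,8S)-8-(tert-butyldimethylsilyloxy)-6-methoxy-7-(4-methoxybenzyloxy)-2-(methoxymethoxy)undec-10-en-4-yn-3-ol, via bromomagnesium propargylic alkoxide 13 (not isolated), via terminal alkyne methyl ether 14 (not isolated), via alkynylmagnesium bromide 15 (not isolated)
Conditions: 8 in PhMe, 12 (1.5 equiv, THF), −78 °C; MeOTf, −78 to 0 °C, Ar purge; EtMgBr, 0 °C to rt; 11 in PhMe, −78 to −40 °C; aq NH4Cl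
Reagents that add atoms: methyl trifluoromethanesulfonate, COS(=O)(=O)C(F)(F)F
Why: The magnesium of 12 is held between the C8 carbonyl oxygen and the C7 PMB-ether oxygen of 8 in a five-membered chelate (the bulky C6 silyl ether does not compete), and the ethynyl group attacks the carbonyl face away from the C6 branch, so alkoxide 13 forms with O7 and O8 syn (the 8S arrangement of the target). MeOTf, a far stronger methylating agent than MeI, then alkylates the alkoxide oxygen in the same flask to give 14, EtMgBr metalates the terminal alkyne to 15, and 15 adds to the MOM-chelated aldehyde 11 on the face away from the C13 methyl, giving the 11,12-syn alcohol (11R) with C8 as methyl ether and C11 as free hydroxyl simply through the order of addition. The closest known reaction type is the Cram-chelate addition of alkynyl Grignard reagents to α-alkoxy aldehydes, used here twice on one acetylene unit and combined with O-methylation of a metal alkoxide and metalation of a terminal alkyne. No ring is closed; the new bonds C8–C9 and C10–C11 arise from two intermolecular 1,2-additions. The step needs 1,2-syn facial selectivity at both aldehydes and mono-addition of the C2 unit in the first stage: the former is secured by the chelating α-ethers, the non-chelating silyl ether, a bulk solvent of low donor strength and low temperature, the latter by excess 12 at −78 °C, and minor C8 or C11 epimers should be separable at the stage of alcohol 16.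

Step 11
Reactants: 16 C4–C13 enynol
Product: 17 (Z)-vinylsilane, the C9-triethoxysilyl alkene with H at C10 and C8 trans to C11 (other groups as in 16)
Conditions: (EtO)3SiH, [Cp*Ru(MeCN)3]PF6 (5 mol %), CH2Cl2, 0 °C to rt
Reagents that add atoms: triethoxysilane, CCO[SiH](OCC)OCC
Why: Ruthenium-catalysed trans-hydrosilylation adds Si–H anti across the internal alkyne (silicon expected distal to the free hydroxyl, though either regioisomer gives the same alkene) and leaves the terminal alkene alone; it avoids the hydroalumination route, whose C9–metal intermediate would expel the C8 methoxy group to an allene.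

Step 12
Reactants: 17 (Z)-vinylsilane
Product: 18 (2R,3R,4E,6S,7R,8S)-8-(tert-butyldimethylsilyloxy)-6-methoxy-7-(4-methoxybenzyloxy)-2-(methoxymethoxy)undeca-4,10-dien-3-ol (E-allylic alcohol; 11-OH, 12-OMOM)
Conditions: AgF, THF/MeOH/H2O, rt, dark
Reagents that add atoms: none
Why: Fluoride-assisted transfer of the alkenyl group from silicon to silver and protonation with retention (protodesilylation) should turn the Z-vinylsilane into the E-1,2-disubstituted alkene, and AgF is mild enough to spare the secondary TBS ether.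

Step 13
Reactants: 18 E-allylic alcohol
Product: 19 C11 acetate of 18 (12-OMOM retained)
Conditions: Ac2O, pyridine, DMAP (cat.), CH2Cl2, 0 °C to rt
Reagents that add atoms: acetic anhydride, CC(=O)OC(C)=O
Why: DMAP-catalysed acetylation of the only free hydroxyl installs the first target acetate and blocks O11 from capturing the MOM-derived oxocarbenium ion as a cyclic methylene acetal in the next step.

Step 14
Reactants: 19 C11 acetate with 12-OMOM
Product: 20 C12 alcohol with 11-OAc (6-OTBS, 7-OPMB, 8-OMe unchanged)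
Conditions: TMSOTf, 2,2'-bipyridyl, CH2Cl2, 0 °C to rt; then H2O
Reagents that add atoms: none
Why: Silyl triflate buffered by bipyridyl activates only the acetal oxygen, converting the MOM ether into an N-(alkoxymethyl)pyridinium salt that water hydrolyses near neutrality (chemoselective MOM cleavage); plain PMB and methyl ethers, the silyl ether and the acetate are not activated, and any O11-to-O12 acetyl shift is harmless.

Step 15
Reactants: 20 C12 alcohol with 11-OAc
Product: 21 11,12-diacetate (6-OTBS, 7-OPMB, 8-OMe)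
Conditions: Ac2O, pyridine, DMAP (cat.), CH2Cl2, rt
Reagents that add atoms: acetic anhydride, CC(=O)OC(C)=O
Why: DMAP-catalysed acetylation of the remaining hydroxyl completes the diacetate, converging any acetyl-migrated isomer from step 14.

Step 16
Reactants: 21 11,12-diacetate silyl ether
Product: 22 C6 alcohol (11,12-diacetate, 7-OPMB, 8-OMe)
Conditions: HF·pyridine, pyridine, THF, 0 °C to rt
Reagents that add atoms: none
Why: Buffered fluoride desilylation removes the secondary TBS ether without touching the acetates or the PMB ether, and no acyl shift to O6 is expected because O7 is blocked and the acetates are remote.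

Step 17
Reactants: 22 C6 alcohol
Product: 23 C6 acrylate (11,12-diacetate, 7-OPMB, 8-OMe)
Conditions: acryloyl chloride, i-Pr2NEt, CH2Cl2, −78 to 0 °C
Reagents that add atoms: acryloyl chloride, C=CC(=O)Cl
Why: Acylation of the single free secondary alcohol with the acid chloride under amine base gives the acrylate; low temperature and the absence of nucleophilic catalyst limit conjugate addition and polymerisation.

Step 18
Reactants: 23 C6 acrylate
Product: 24 (6S)-6-[(1S,2S,3E,5R,6R)-5,6-diacetoxy-2-methoxy-1-(4-methoxybenzyloxy)hept-3-en-1-yl]-5,6-dihydro-2H-pyran-2-one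
Conditions: second-generation Grubbs catalyst (H2IMes)(PCy3)Cl2Ru=CHPh (5–10 mol %), CH2Cl2 (2 mM), 40 °C
Reagents that add atoms: none
Why: In this ring-closing metathesis the ruthenium alkylidene forms at the terminal alkene and closes the six-membered unsaturated lactone onto the acrylate with loss of ethylene; the C9=C10 alkene, E-disubstituted, electron-poor and flanked by two branched oxygenated carbons, should not compete.

Step 19
Reactants: 24 7-O-PMB lactone
Product: 25 (6S)-6-[(1S,2S,3E,5R,6R)-5,6-diacetoxy-1-hydroxy-2-methoxyhept-3-en-1-yl]-5,6-dihydro-2H-pyran-2-one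
Conditions: DDQ, CH2Cl2/pH 7 phosphate buffer, 0 °C to rt
Reagents that add atoms: none
Why: Oxidative PMB cleavage by DDQ (hydride abstraction at the electron-rich benzylic position, hydrolysis of the oxocarbenium ion) frees the C7 hydroxyl under neutral conditions that spare the acetates, the allylic methyl ether and the unsaturated lactone.

**Compound list**

1 | 2-deoxy-D-ribose (open-chain form drawn) | OC[C@@H](O)[C@@H](O)CC=O | starting material
2 | (2R,3S)-hex-5-ene-1,2,3-triol | OC[C@@H](O)[C@@H](O)CC=C | intermediate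
3 | (S)-1-[(R)-2,2-dimethyl-1,3-dioxolan-4-yl]but-3-en-1-ol | CC1(C)OC[C@@H](O1)[C@@H](O)CC=C | intermediate
4 | tert-butyl{[(S)-1-((R)-2,2-dimethyl-1,3-dioxolan-4-yl)but-3-en-1-yl]oxy}dimethylsilane | CC1(C)OC[C@@H](O1)[C@H](CC=C)O[Si](C)(C)C(C)(C)C | intermediate
5 | (2R,3S)-3-(tert-butyldimethylsilyloxy)hex-5-ene-1,2-diol | OC[C@@H](O)[C@H](CC=C)O[Si](C)(C)C(C)(C)C | intermediate
6 | (4R)-4-[(1S)-1-(tert-butyldimethylsilyloxy)but-3-en-1-yl]-2-(4-methoxyphenyl)-1,3-dioxolane (both acetal epimers) | COc1ccc(cc1)C1OC[C@@H](O1)[C@H](CC=C)O[Si](C)(C)C(C)(C)C | intermediate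
7 | (2R,3S)-3-(tert-butyldimethylsilyloxy)-2-(4-methoxybenzyloxy)hex-5-en-1-ol | OC[C@@H](OCc1ccc(OC)cc1)[C@H](CC=C)O[Si](C)(C)C(C)(C)C | intermediate
8 | (2S,3S)-3-(tert-butyldimethylsilyloxy)-2-(4-methoxybenzyloxy)hex-5-enal (C4–C8 aldehyde) | O=C[C@@H](OCc1ccc(OC)cc1)[C@H](CC=C)O[Si](C)(C)C(C)(C)C | intermediate
9 | methyl (R)-lactate | COC(=O)[C@@H](C)O | starting material
10 | methyl (R)-2-(methoxymethoxy)propanoate | COC(=O)[C@@H](C)OCOC | intermediate
11 | (R)-2-(methoxymethoxy)propanal (C11–C13 aldehyde) | O=C[C@@H](C)OCOC | intermediate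
12 | ethynylmagnesium bromide | C#C[Mg]Br | starting material
13 | bromomagnesium (3S,4R,5S)-5-(tert-butyldimethylsilyloxy)-4-(4-methoxybenzyloxy)oct-7-en-1-yn-3-olate | C#C[C@H](O[Mg]Br)[C@@H](OCc1ccc(OC)cc1)[C@H](CC=C)O[Si](C)(C)C(C)(C)C | intermediate (not isolated)
14 | (3S,4R,5S)-5-(tert-butyldimethylsilyloxy)-3-methoxy-4-(4-methoxybenzyloxy)oct-7-en-1-yne | C#C[C@H](OC)[C@@H](OCc1ccc(OC)cc1)[C@H](CC=C)O[Si](C)(C)C(C)(C)C | intermediate (not isolated)
15 | [(3S,4R,5S)-5-(tert-butyldimethylsilyloxy)-3-methoxy-4-(4-methoxybenzyloxy)oct-7-en-1-yn-1-yl]magnesium bromide | Br[Mg]C#C[C@H](OC)[C@@H](OCc1ccc(OC)cc1)[C@H](CC=C)O[Si](C)(C)C(C)(C)C | intermediate (not isolated)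
16 | (2R,3R,6S,7R,8S)-8-(tert-butyldimethylsilyloxy)-6-methoxy-7-(4-methoxybenzyloxy)-2-(methoxymethoxy)undec-10-en-4-yn-3-ol (C4–C13 enynol) | CO[C@@H](C#C[C@@H](O)[C@@H](C)OCOC)[C@@H](OCc1ccc(OC)cc1)[C@H](CC=C)O[Si](C)(C)C(C)(C)C | intermediate
17 | (Z)-vinylsilane: C9-triethoxysilyl alkene, H at C10, C8 trans to C11, other groups as in 16 | CO[C@@H](/C(=C/[C@@H](O)[C@@H](C)OCOC)[Si](OCC)(OCC)OCC)[C@@H](OCc1ccc(OC)cc1)[C@H](CC=C)O[Si](C)(C)C(C)(C)C | intermediate
18 | (2R,3R,4E,6S,7R,8S)-8-(tert-butyldimethylsilyloxy)-6-methoxy-7-(4-methoxybenzyloxy)-2-(methoxymethoxy)undeca-4,10-dien-3-ol | CO[C@@H](/C=C/[C@@H](O)[C@@H](C)OCOC)[C@@H](OCc1ccc(OC)cc1)[C@H](CC=C)O[Si](C)(C)C(C)(C)C | intermediate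
19 | C11 acetate of 18 (12-OMOM, 6-OTBS, 7-OPMB, 8-OMe) | CO[C@@H](/C=C/[C@@H](OC(C)=O)[C@@H](C)OCOC)[C@@H](OCc1ccc(OC)cc1)[C@H](CC=C)O[Si](C)(C)C(C)(C)C | intermediate
20 | C12 alcohol with 11-OAc (6-OTBS, 7-OPMB, 8-OMe) | CO[C@@H](/C=C/[C@@H](OC(C)=O)[C@@H](C)O)[C@@H](OCc1ccc(OC)cc1)[C@H](CC=C)O[Si](C)(C)C(C)(C)C | intermediate
21 | 11,12-diacetate (6-OTBS, 7-OPMB, 8-OMe) | CO[C@@H](/C=C/[C@@H](OC(C)=O)[C@@H](C)OC(C)=O)[C@@H](OCc1ccc(OC)cc1)[C@H](CC=C)O[Si](C)(C)C(C)(C)C | intermediate
22 | C6 alcohol (11,12-diacetate, 7-OPMB, 8-OMe) | CO[C@@H](/C=C/[C@@H](OC(C)=O)[C@@H](C)OC(C)=O)[C@@H](OCc1ccc(OC)cc1)[C@H](CC=C)O | intermediate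
23 | C6 acrylate (11,12-diacetate, 7-OPMB, 8-OMe) | CO[C@@H](/C=C/[C@@H](OC(C)=O)[C@@H](C)OC(C)=O)[C@@H](OCc1ccc(OC)cc1)[C@H](CC=C)OC(=O)C=C | intermediate
24 | (6S)-6-[(1S,2S,3E,5R,6R)-5,6-diacetoxy-2-methoxy-1-(4-methoxybenzyloxy)hept-3-en-1-yl]-5,6-dihydro-2H-pyran-2-one | CO[C@@H](/C=C/[C@@H](OC(C)=O)[C@@H](C)OC(C)=O)[C@@H](OCc1ccc(OC)cc1)[C@@H]1CC=CC(=O)O1 | intermediate
25 | (6S)-6-[(1S,2S,3E,5R,6R)-5,6-diacetoxy-1-hydroxy-2-methoxyhept-3-en-1-yl]-5,6-dihydro-2H-pyran-2-one | CO[C@@H](/C=C/[C@@H](OC(C)=O)[C@@H](C)OC(C)=O)[C@@H](O)[C@@H]1CC=CC(=O)O1 | target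

**Step count**

Total step count: 19 (steps 1–7 to aldehyde 8, steps 8–9 to aldehyde 11, step 10, steps 11–19).
Longest linear sequence: 17 steps (steps 1–7 and 10–19).

**Steps most likely to fail**

Step 10. What may go wrong: sluggish O-methylation of the magnesium alkoxide before the alkyne is remetalated, double addition of the acetylene unit to 8, or poor facial selectivity in the second addition (alkynyl Grignard reagents are often only moderately chelation-selective). Fallback, setting out from 8 and 10 and coming back at 16: the union is done stepwise with catalyst control at C11. Aldehyde 8 is treated with 12 (THF/PhMe, −78 °C) and quenched to give (3S,4R,5S)-5-(tert-butyldimethylsilyloxy)-4-(4-methoxybenzyloxy)oct-7-en-1-yn-3-ol F1, which is freed of its C8 epimer by chromatography and methylated (NaH, MeI, THF) to give 14 as an isolated compound. Ester 10 is converted with MeNH(OMe)·HCl and i-PrMgCl into (R)-N-methoxy-2-(methoxymethoxy)-N-methylpropanamide F2. Lithiated 14 (n-BuLi, THF, −78 °C) is acylated by F2 to give the C11 ynone F3. Noyori transfer hydrogenation of F3 with RuCl[(S,S)-TsDPEN](p-cymene) in i-PrOH then sets C11 under catalyst control and gives 16. The (S,S) catalyst is the one expected by analogy with simple ynones; the (R,R) catalyst would be used should the sense prove opposite.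

Step 14. What may go wrong: concurrent loss of the PMB or TBS ether, or ionisation at the allylic acetate or allylic methyl ether, under silyl triflate activation. Fallback, setting out from 18 and coming back at 24: both acid-labile groups are removed together and the oxygens are re-differentiated by a cyclic ketal. Alcohol 18 is treated with HCl (cat.) in MeOH at 40 °C, which removes the MOM and the TBS group, to give the C6,C11,C12-triol F4. 2,2-Dimethoxypropane with PPTS ties O11 and O12 into the trans-acetonide and leaves the 11,12-O-isopropylidene C6 alcohol F5. Acryloyl chloride with i-Pr2NEt gives the 11,12-O-isopropylidene C6 acrylate F6. Ring-closing metathesis as in step 18 gives the 11,12-O-isopropylidene 7-O-PMB lactone F7. Aqueous AcOH at 45 °C gives the 11,12-diol 7-O-PMB lactone F8, and diacetylation (Ac2O, pyridine, DMAP) gives 24.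

Step 18. What may go wrong: the ruthenium alkylidene formed at C4 engages the C9=C10 alkene instead of the acrylate (cyclohexene formation with loss of the C10–C13 chain), or intermolecular metathesis dominates. Fallback, setting out from 21 and coming back at 24: the lactone is made by Z-olefination and lactonisation instead of metathesis. The terminal alkene of 21 is cleaved selectively (OsO4 cat., NaIO4, 2,6-lutidine, dioxane/H2O; the C9=C10 alkene is hindered and deactivated by two allylic oxygens) to give the C4 aldehyde F9. Still–Gennari olefination with (CF3CH2O)2P(O)CH2CO2Me, KN(SiMe3)2 and 18-crown-6 in THF at −78 °C gives the Z-enoate methyl ester F10. HF·pyridine removes the TBS group, and the freed C6 hydroxyl closes onto the Z-ester (PPTS, PhH if needed) to give 24.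

Further compounds
F1 | step 10 | (3S,4R,5S)-5-(tert-butyldimethylsilyloxy)-4-(4-methoxybenzyloxy)oct-7-en-1-yn-3-ol | C#C[C@H](O)[C@@H](OCc1ccc(OC)cc1)[C@H](CC=C)O[Si](C)(C)C(C)(C)C
F2 | step 10 | (R)-N-methoxy-2-(methoxymethoxy)-N-methylpropanamide | CON(C)C(=O)[C@@H](C)OCOC
F3 | step 10 | (2R,6S,7R,8S)-8-(tert-butyldimethylsilyloxy)-6-methoxy-7-(4-methoxybenzyloxy)-2-(methoxymethoxy)undec-10-en-4-yn-3-one | CO[C@@H](C#CC(=O)[C@@H](C)OCOC)[C@@H](OCc1ccc(OC)cc1)[C@H](CC=C)O[Si](C)(C)C(C)(C)C
F4 | step 14 | C6,C11,C12-triol (7-OPMB, 8-OMe, C9=C10 E, C5 allyl) | CO[C@@H](/C=C/[C@@H](O)[C@@H](C)O)[C@@H](OCc1ccc(OC)cc1)[C@H](CC=C)O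
F5 | step 14 | 11,12-O-isopropylidene C6 alcohol (7-OPMB, 8-OMe) | CO[C@@H](/C=C/[C@H]1OC(C)(C)O[C@@H]1C)[C@@H](OCc1ccc(OC)cc1)[C@H](CC=C)O
F6 | step 14 | 11,12-O-isopropylidene C6 acrylate (7-OPMB, 8-OMe) | CO[C@@H](/C=C/[C@H]1OC(C)(C)O[C@@H]1C)[C@@H](OCc1ccc(OC)cc1)[C@H](CC=C)OC(=O)C=C
F7 | step 14 | 11,12-O-isopropylidene 7-O-PMB lactone | CO[C@@H](/C=C/[C@H]1OC(C)(C)O[C@@H]1C)[C@@H](OCc1ccc(OC)cc1)[C@@H]2CC=CC(=O)O2
F8 | step 14 | 11,12-diol 7-O-PMB lactone | CO[C@@H](/C=C/[C@@H](O)[C@@H](C)O)[C@@H](OCc1ccc(OC)cc1)[C@@H]1CC=CC(=O)O1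
F9 | step 18 | C4 aldehyde (6-OTBS, 7-OPMB, 8-OMe, 11,12-diacetate) | CO[C@@H](/C=C/[C@@H](OC(C)=O)[C@@H](C)OC(C)=O)[C@@H](OCc1ccc(OC)cc1)[C@H](CC=O)O[Si](C)(C)C(C)(C)C
F10 | step 18 | methyl (2Z)-enoate, C2–C13 chain (6-OTBS, 7-OPMB, 8-OMe, 11,12-diacetate) | CO[C@@H](/C=C/[C@@H](OC(C)=O)[C@@H](C)OC(C)=O)[C@@H](OCc1ccc(OC)cc1)[C@H](C/C=C\C(=O)OC)O[Si](C)(C)C(C)(C)C
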